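The ratio of isomer of the product A to target climbs in the elm run from 1.99 at 0.333 h to 2.97 at 4.00 h. What does it reach in a new flask?

| setting | elm | alder | oak | flask |
|---|---|---|---|---|
| substrate | 0.25 M | 0.25 M | 0.12 M | 0.25 M |
| other conformer | 0.25 M | 0.25 M | 0.25 M | 0.250 M |
| catalyst | 42 mM | 66 mM | 30 mM | 30 mM |
| remark | run made earlier | run made earlier | run made earlier |  |
| time |  |  |  | 4.0 h |

| run | time / h | isomer of the product A / % | target / % |
|---|---|---|---|
| elm | 0.333 | 39.0 | 19.6 |
| elm | 0.667 | 53.1 | 23.0 |
| elm | 1.00 | 57.8 | 22.7 |
| elm | 2.00 | 60.5 | 20.6 |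
| elm | 4.00 | 60.8 | 20.5 |
| alder | 0.333 | 48.6 | 24.8 |
| alder | 1.00 | 59.4 | 22.8 |
| alder | 2.00 | 59.4 | 21.4 |
| alder | 3.00 | 60.0 | 20.8 |
| alder | 4.00 | 60.0 | 21.0 |
| oak | 0.833 | 53.4 | 20.1 |
| oak | 1.50 | 60.2 | 20.4 |
| oak | 2.50 | 62.8 | 19.7 |
| oak | 3.00 | 62.5 | 19.4 |
| oak | 4.00 | 62.3 | 19.1 |

(readings scatter by 0.3 percentage points)

- percentages count the substrate that a species holds: one homo dimer counts as two
- steps that have been proposed: substrate <-> other conformer; substrate + catalyst -> catalyst + target; catalyst + other conformer -> catalyst + isomer of the product A; target <-> isomer of the product B; 2 substrate -> homo dimer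

- ratio of isomer of the product A to target at 40 s
- ratio of isomer of the product A to target at 12 min
- ratio of isomer of the product A to target at 4.0 h
- which of isomer of the product A and target there is more of at 4.0 h

Does the ratio stop? It seems to: target in the elm run reads 20.6% at 2.00 h and 20.5% at 4.00 h, with a scatter of 0.3 percentage points.

What stays close between runs? Not target itself, but the end share of target: the target reading at 4.00 h divided by what isomer of the product A leaves over. It reads 0.523 in elm, 0.525 in alder and 0.507 in oak, with a mean of 0.518. If the remainder is mainly isomer of the product B, this is an equilibrium share of that pair.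

So what does the flask give? It has the substrate and other conformer charges of elm and alder, with less catalyst than either. A straight line in catalyst through their end readings gives 61.2% isomer of the product A, although those readings differ by just 0.8 points. My end ratio is then 3.04, with isomer of the product A ahead.

And earlier? The share says nothing there, and 12 min and 40 s come earlier than any reading. The first ratios, 1.99 in elm and 1.96 in alder, suggest about that value at 12 min; for 40 s I commit to no figure.

The forecast gives 1.7 (range 1.1 to 3.2) at 40 s, 1.85 at 12 min and 3 at 4.0 h, with isomer of the product A ahead, and says of the earliest time that “the ratio reflects intrinsic selectivity before exchange completes”.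

The flask gives 2.80, 2.01 and 2.97, with isomer of the product A ahead at 61.0% against 20.6% target, so its end share is 0.527 against my 0.518.

    substrate ⇌ other conformer (K = 0.550, k = 0.00210 s⁻¹)
    substrate + catalyst → catalyst + target (k = 0.0120 M⁻¹ s⁻¹)
    catalyst + other conformer → catalyst + isomer of the product A (k = 0.0360 M⁻¹ s⁻¹)
    target ⇌ isomer of the product B (K = 0.890, k = 3.70 × 10⁻⁴ s⁻¹)
    2 substrate → homo dimer (k = 4.60 × 10⁻⁶ M⁻¹ s⁻¹)

The slowest mode of the flask has a half-life of 0.323 h at 4.0 h, much shorter than the 4.0 h of the run. Target in the flask reads 20.9% at 2.00 h and 20.6% at 40.0 h, and a reading ten times later makes no difference to the end ratio.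

In the neighbour flask with c(substrate) = 0.062 M, isomer of the product A ends at 63.9%, so the share gives 18.7% target and a ratio of 3.42. The computed values are 19.0% and 3.36.

The earlier runs and the new flask are simulated with made-up constants, and the scatter is random.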